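**Plan**

1. Locants: the cyclohexane is C5 (CH carrying CMe2OH), C6 and C7 (CH2CH2), C8 (CHCH3), C9 (spiro C–O), C10 (C(CH3)CH2CH2CO2H); the furan and seven-membered ring are numbered as in cyclohepta[b]furan (O1, C2 = C9, C3, C3a, C4–C8, C8a).
2. Retrosynthesis: the tropone is cut at C3a–C4 and C6–C7 (vinylcarbenoid [4+3]), then O1–C8a (alkyne hydroalkoxylation), C3–C3a (epoxide alkynylation) and C9–C3 (methylene transfer to a C9 ketone); last, C5–C6 and C7–C8 are cut together (ethylene plus a dearomatised phenol).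
3. Enabling feature: ring B has a bare C6H2–C7H2 edge between two CH carbons (C5, C8), next to the O-bearing C9 and the quaternary C10. This is the [4+2] retron of ethylene with a 6,6-disubstituted cyclohexa-2,4-dienone (C9 = C=O, C10 = sp3, C5/C8 = diene termini), i.e. a dearomatised 2,4-dimethylphenol whose two remaining ring carbons are cut out later (one becomes the carbinol carbon on C5, one leaves as CO).
4. Forward order: phenol + acrylic acid, asymmetric spirolactonisation, ethylene Diels–Alder (ring B), reductive methylation (C10), epoxide (C9), ozonolysis/decarbonylation/MeMgBr, alkynylation and gold cyclisation (spirodihydrofuran), [4+3]/DDQ/singlet oxygen (tropone), fluoride.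
5. Stereochemistry: a chiral aryl iodide sets the spiro centre of the dienone, which only relays chirality. It directs ethylene to one face (C5, C8) and is then erased; C10 and C9 are set by attack on the etheno-bridge face of the bicycle, and C8 by stereoretentive decarbonylation.

Key step: step 4

Remark: the sense of induction in step 3 and the diene face used in step 4 are assigned by analogy with related ortho-quinol esters; if either is opposite, the antipodal aryl iodide is used so that 9 is obtained as drawn.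

**Route**

Step 1
Reactants: 1 2,4-dimethylphenol; 2 acrylic acid
Product: 3 6,8-dimethyl-3,4-dihydro-2H-chromen-2-one
Conditions: TfOH (10 mol%), toluene, 110 °C, Dean–Stark
Reagents that add atoms: none
Why: Acid-catalysed Friedel–Crafts conjugate addition of the phenol to acrylic acid at its only free ortho position, followed by lactonisation (tandem hydroarylation–esterification), should give the dihydrocoumarin.

Step 2
Reactants: 3 6,8-dimethyl-3,4-dihydro-2H-chromen-2-one
Product: 4 3-(2-hydroxy-3,5-dimethylphenyl)propanoic acid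
Conditions: NaOH (2.5 equiv), H2O/THF, rt; then HCl to pH 2, 0 °C
Reagents that add atoms: sodium hydroxide, [Na+].[OH-]
Why: Saponification of the aryl lactone, with cold acidification so that the free hydroxy acid is isolated before it relactonises.

Step 3
Reactants: 4 3-(2-hydroxy-3,5-dimethylphenyl)propanoic acid
Product: 5 (5R)-7,9-dimethyl-1-oxaspiro[4.5]deca-6,8-diene-2,10-dione
Conditions: (2R,2'R)-2,2'-[(2-iodo-1,3-phenylene)bis(oxy)]bis(N-mesitylpropanamide) (10 mol%), mCPBA (1.2 equiv), CH2Cl2/(CF3)2CHOH, −20 °C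
Reagents that add atoms: none
Why: Catalytic enantioselective oxidative dearomatising spirolactonisation: mCPBA oxidises the aryl iodide to a chiral trivalent iodine species that activates the phenol, and the tethered carboxyl group attacks the ipso carbon in a 5-exo mode on the face selected by the lactamide arms, which sets the spiro centre.

Step 4
Reactants: 5 (5R)-7,9-dimethyl-1-oxaspiro[4.5]deca-6,8-diene-2,10-dione; 6 ethylene
Product: 7 4,6-dimethylspiro[bicyclo[2.2.2]oct-5-ene-2,2'-oxolane]-3,5'-dione (lactone O on the side of the C7–C8 ethano bridge)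
Conditions: ethylene (50 bar), toluene, BHT (1 mol%), 120 °C, autoclave, dark
Reagents that add atoms: none
Why: Thermal, concerted suprafacial [4+2] (Diels–Alder) addition of ethylene across C6 and C9 of 5, the termini of the cyclohexa-2,4-dienone diene; the closest known reaction type is the Diels–Alder trapping of ortho-quinol esters and masked ortho-benzoquinones by alkenes to give bicyclo[2.2.2]octenones. The future cyclohexane (ring B) is closed through a six-membered pericyclic transition state in which both new C–C bonds (C5–C6 and C7–C8) form on one face, so it appears as the boat of a bicyclo[2.2.2]oct-5-en-2-one whose etheno bridge is cut out later. The two new stereocentres are the bridgeheads (future C5 and C8): their relative configuration follows from suprafacial addition, and their absolute configuration from the spiro centre of 5, because ethylene should approach the diene face that carries the lactone oxygen and not the lactone CH2 (the contrasteric preference known for 6-acyloxy- and 6-alkoxycyclohexa-2,4-dienones). Ethylene is symmetrical, so no regiochemistry arises; the selectivity needed is facial, and it matters because the spiro centre is erased in step 5, so addition on the other face would lead into the enantiomeric series (any minor adduct is removed by chromatography at the stage of 7). The methyl groups at C7 and C9 of 5 suppress the usual Diels–Alder dimerisation of such dienones, which allows forcing conditions for the unactivated dienophile.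

Step 5
Reactants: 7 4,6-dimethylspiro[bicyclo[2.2.2]oct-5-ene-2,2'-oxolane]-3,5'-dione
Product: 9 3-(2,4,6-trimethyl-3-oxobicyclo[2.2.2]oct-5-en-2-yl)propanoic acid (2-methyl syn to the C5=C6 bridge), via dilithium enolate carboxylate 8 (not isolated)
Conditions: Li (2.2 equiv), NH3/THF, −78 °C; then MeI (5 equiv), −78 to −33 °C; aq NH4Cl
Reagents that add atoms: iodomethane, CI
Why: Dissolving-metal cleavage of the α-acyloxy ketone gives the enolate regiospecifically and frees the carboxylate (reductive alkylation), and MeI should alkylate the enolate carbon from the etheno-bridge face, which is less shielded than the ethano-bridge face with its inward C–H bonds, so the C10 methyl ends syn to the alkene bridge.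

Step 6
Reactants: 9 3-(2,4,6-trimethyl-3-oxobicyclo[2.2.2]oct-5-en-2-yl)propanoic acid
Product: 10 2-(trimethylsilyl)ethyl 3-(2,4,6-trimethyl-3-oxobicyclo[2.2.2]oct-5-en-2-yl)propanoate
Conditions: 2-(trimethylsilyl)ethanol (1.5 equiv), EDC·HCl, DMAP (cat.), CH2Cl2, 0 °C to rt
Reagents that add atoms: 2-(trimethylsilyl)ethanol, C[Si](C)(C)CCO
Why: Carbodiimide (Steglich-type) esterification gives an ester that is inert to the later steps and can be removed by fluoride without touching the tropone methyl ester.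

Step 7
Reactants: 10 2-(trimethylsilyl)ethyl 3-(2,4,6-trimethyl-3-oxobicyclo[2.2.2]oct-5-en-2-yl)propanoate
Product: 11 2-(trimethylsilyl)ethyl 3-(1',3',5'-trimethylspiro[oxirane-2,2'-bicyclo[2.2.2]oct[5]en]-3'-yl)propanoate (oxirane CH2 syn to the etheno bridge)
Conditions: Me3SI (2 equiv), KN(SiMe3)2 (1.9 equiv), THF, −10 to 0 °C
Reagents that add atoms: trimethylsulfonium iodide, C[S+](C)C.[I-]
Why: Corey–Chaykovsky methylene transfer: the sulfonium ylide should add irreversibly to the ketone from the etheno-bridge face (the other face is blocked by the ethano bridge and the propanoate chain), which places the new CH2 syn to the alkene bridge and the oxygen anti and so sets C9.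

Step 8
Reactants: 11 2-(trimethylsilyl)ethyl 3-(1',3',5'-trimethylspiro[oxirane-2,2'-bicyclo[2.2.2]oct[5]en]-3'-yl)propanoate
Product: 12 2-(trimethylsilyl)ethyl 3-(7-acetyl-4-formyl-4,8-dimethyl-1-oxaspiro[2.5]octan-8-yl)propanoate
Conditions: O3, CH2Cl2/MeOH, NaHCO3, −78 °C; then Me2S, −78 °C to rt
Reagents that add atoms: ozone, O=[O+][O-]
Why: Ozonolysis with reductive work-up cleaves the only C=C bond, which opens the bicycle to the cyclohexane and turns the two alkene carbons into an acetyl group on C5 and a formyl group on C8, while epoxide and ester are inert to ozone.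

Step 9
Reactants: 12 2-(trimethylsilyl)ethyl 3-(7-acetyl-4-formyl-4,8-dimethyl-1-oxaspiro[2.5]octan-8-yl)propanoate
Product: 13 2-(trimethylsilyl)ethyl 3-(7-acetyl-4,8-dimethyl-1-oxaspiro[2.5]octan-8-yl)propanoate
Conditions: RhCl(PPh3)3 (1.1 equiv), toluene, 110 °C
Reagents that add atoms: none
Why: Tsuji–Wilkinson decarbonylation (oxidative addition of the aldehyde C–H bond to monovalent rhodium, CO de-insertion, C–H reductive elimination from a coordinatively saturated alkyl hydride) replaces CHO by H with retention, which leaves the C8 methyl trans to the C5 substituent.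

Step 10
Reactants: 13 2-(trimethylsilyl)ethyl 3-(7-acetyl-4,8-dimethyl-1-oxaspiro[2.5]octan-8-yl)propanoate
Product: 14 2-(trimethylsilyl)ethyl 3-[7-(2-hydroxypropan-2-yl)-4,8-dimethyl-1-oxaspiro[2.5]octan-8-yl]propanoate
Conditions: MeMgBr (1.3 equiv), CeCl3 (1.5 equiv), THF, −78 °C; aq NH4Cl
Reagents that add atoms: methylmagnesium bromide, C[Mg]Br
Why: The organocerium reagent should add to the methyl ketone faster than to the ester or the epoxide and is too weakly basic to epimerise C5.

Step 11
Reactants: 14 2-(trimethylsilyl)ethyl 3-[7-(2-hydroxypropan-2-yl)-4,8-dimethyl-1-oxaspiro[2.5]octan-8-yl]propanoate; 15 2-methylbut-1-en-3-yne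
Product: 16 2-(trimethylsilyl)ethyl 3-[2-hydroxy-6-(2-hydroxypropan-2-yl)-1,3-dimethyl-2-(4-methylpent-4-en-2-yn-1-yl)cyclohexyl]propanoate
Conditions: 15 (3.5 equiv), n-BuLi (3.2 equiv), THF, −78 °C; BF3·OEt2 (2 equiv); then 14, −78 °C; aq NH4Cl
Reagents that add atoms: none
Why: BF3-promoted SN2 opening of the 2,2-disubstituted epoxide by the lithium acetylide at the CH2 carbon leaves the C9–O stereocentre untouched, and the cold quench avoids lactonisation onto the chain ester.

Step 12
Reactants: 16 2-(trimethylsilyl)ethyl 3-[2-hydroxy-6-(2-hydroxypropan-2-yl)-1,3-dimethyl-2-(4-methylpent-4-en-2-yn-1-yl)cyclohexyl]propanoate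
Product: 17 2-(trimethylsilyl)ethyl 3-[7-(2-hydroxypropan-2-yl)-6,10-dimethyl-2-(prop-1-en-2-yl)-1-oxaspiro[4.5]dec-2-en-6-yl]propanoate
Conditions: Ph3PAuNTf2 (2 mol%), toluene, 4 Å MS, 0 °C to rt; then Et3N
Reagents that add atoms: none
Why: Gold-catalysed 5-endo-dig hydroalkoxylation of the homopropargylic tertiary alcohol (π-activation by monovalent gold, anti attack of the hydroxyl on the distal alkyne carbon, protodeauration) should give the spiro 2,3-dihydrofuran, a 2-alkoxy-1,3-diene, under neutral conditions.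

Step 13
Reactants: 17 2-(trimethylsilyl)ethyl 3-[7-(2-hydroxypropan-2-yl)-6,10-dimethyl-2-(prop-1-en-2-yl)-1-oxaspiro[4.5]dec-2-en-6-yl]propanoate
Product: 18 2-(trimethylsilyl)ethyl 3-[6,10-dimethyl-2-(prop-1-en-2-yl)-7-{2-[(triethylsilyl)oxy]propan-2-yl}-1-oxaspiro[4.5]dec-2-en-6-yl]propanoate
Conditions: Et3SiOTf (1.5 equiv), 2,6-lutidine (3 equiv), CH2Cl2, −78 °C
Reagents that add atoms: triethylsilyl trifluoromethanesulfonate, CC[Si](CC)(CC)OS(=O)(=O)C(F)(F)F
Why: Silyl triflate with a hindered amine silylates the tertiary alcohol (the reagent pair used to make silyloxydienes, so the dienyl ether should survive) and removes the O–H bond that a carbenoid would insert into.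

Step 14
Reactants: 19 methyl 3-methylbut-2-enoate
Product: 20 methyl 2-diazo-3-methylbut-3-enoate
Conditions: 4-acetamidobenzenesulfonyl azide (1.2 equiv), DBU (1.3 equiv), MeCN, 0 °C; used at once
Reagents that add atoms: 4-acetamidobenzenesulfonyl azide, CC(=O)Nc1ccc(cc1)S(=O)(=O)N=[N+]=[N-]
Why: Deconjugative Regitz diazo transfer: DBU removes a γ-proton and the dienolate attacks the sulfonyl azide at the α-carbon to give the vinyldiazoacetate.

Step 15
Reactants: 18 2-(trimethylsilyl)ethyl 3-[6,10-dimethyl-2-(prop-1-en-2-yl)-7-{2-[(triethylsilyl)oxy]propan-2-yl}-1-oxaspiro[4.5]dec-2-en-6-yl]propanoate; 20 methyl 2-diazo-3-methylbut-3-enoate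
Product: 22 methyl 2',5,6',8-tetramethyl-2'-{3-oxo-3-[2-(trimethylsilyl)ethoxy]propyl}-3'-{2-[(triethylsilyl)oxy]propan-2-yl}-3,3a,4,7-tetrahydrospiro[cyclohepta[b]furan-2,1'-cyclohexane]-6-carboxylate (C3a epimers), via divinylcyclopropane 21 (not isolated)
Conditions: Rh2(OPiv)4 (1 mol%), pentane, 36 °C, slow addition of 20 (2 equiv); then toluene, 80 °C
Reagents that add atoms: none
Why: Formal [4+3] cycloaddition by tandem cyclopropanation/Cope rearrangement: the divalent rhodium vinylcarbenoid should add end-on to the unhindered CH2 terminus of the 1,1-disubstituted alkene (the trisubstituted enol ether C=C is too hindered for a donor–acceptor carbenoid), and the divinylcyclopropane rearranges through a boat transition state to the cyclohepta-1,4-diene, whose new C3a stereocentre is destroyed later.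

Step 16
Reactants: 22 the cyclohepta-1,4-diene named in step 15
Product: 23 methyl 2',5,6',8-tetramethyl-2'-{3-oxo-3-[2-(trimethylsilyl)ethoxy]propyl}-3'-{2-[(triethylsilyl)oxy]propan-2-yl}-3,4-dihydrospiro[cyclohepta[b]furan-2,1'-cyclohexane]-6-carboxylate
Conditions: DDQ (1.0 equiv), NaHCO3, benzene, 10 °C to rt
Reagents that add atoms: none
Why: DDQ abstracts hydride from the doubly allylic C7 methylene, and the alkoxy-stabilised pentadienyl cation should lose the C3a proton next to the oxocarbenium carbon, giving the 2-alkoxy-1,3-diene unit (C7=C8–C8a=C3a) inside a cycloheptatriene.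

Step 17
Reactants: 23 the cycloheptatriene named in step 16
Product: 26 methyl 2',5,6',8-tetramethyl-7-oxo-2'-{3-oxo-3-[2-(trimethylsilyl)ethoxy]propyl}-3'-{2-[(triethylsilyl)oxy]propan-2-yl}-3,7-dihydrospiro[cyclohepta[b]furan-2,1'-cyclohexane]-6-carboxylate, via endoperoxide 24 (not isolated), via hydroxy dienone 25 (not isolated)
Conditions: O2, tetraphenylporphyrin (cat.), visible light, CH2Cl2, −40 °C; then Et3N (3 equiv), 0 °C to rt
Reagents that add atoms: dioxygen, O=O
Why: Singlet oxygen adds [4+2] across C3a and C7 of the electron-rich alkoxydiene, Kornblum–DeLaMare cleavage by Et3N removes the only peroxide C–H (at C7) to give the C7 ketone and the C3a alkoxide, and loss of water across C3a–C4 aromatises the ring to the tropone with its carbonyl fixed at C7.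

Step 18
Reactants: 26 the protected tropone named in step 17
Product: 27 3-[3'-(2-hydroxypropan-2-yl)-6-(methoxycarbonyl)-2',5,6',8-tetramethyl-7-oxo-3,7-dihydrospiro[cyclohepta[b]furan-2,1'-cyclohexan]-2'-yl]propanoic acid (CNP0448476.1)
Conditions: Bu4NF (4 equiv), THF, 0 °C to rt; aq NH4Cl (pH 5)
Reagents that add atoms: none
Why: Fluoride cleaves the triethylsilyl ether and triggers β-elimination of the 2-(trimethylsilyl)ethyl ester, conditions that should leave the tropone methyl ester, the vinylogous ester and the tertiary alcohol intact.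

**Compound list**

All compounds from 7 on are single enantiomers with the configuration given by the SMILES. In the monocyclic series the C10 methyl, the C9 CH2 and the C5 substituent lie on one ring face; the C9 oxygen, the C8 methyl and the propanoate chain lie on the other.

1 | 2,4-dimethylphenol | Cc1ccc(O)c(C)c1 | starting material
2 | acrylic acid | C=CC(=O)O | starting material
3 | 6,8-dimethyl-3,4-dihydro-2H-chromen-2-one | O=C1CCc2cc(C)cc(C)c2O1 | intermediate
4 | 3-(2-hydroxy-3,5-dimethylphenyl)propanoic acid | OC(=O)CCc1cc(C)cc(C)c1O | intermediate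
5 | (5R)-7,9-dimethyl-1-oxaspiro[4.5]deca-6,8-diene-2,10-dione | O=C1CC[C@]2(O1)C(=O)C(C)=CC(C)=C2 | intermediate
6 | ethylene | C=C | starting material
7 | 4,6-dimethylspiro[bicyclo[2.2.2]oct-5-ene-2,2'-oxolane]-3,5'-dione, lactone O syn to the ethano bridge | O=C1CC[C@]2(O1)C(=O)[C@@]3(C)CC[C@@H]2C(C)=C3 | intermediate
8 | dilithium 3-(4,6-dimethyl-3-oxidobicyclo[2.2.2]octa-2,5-dien-2-yl)propanoate (not isolated) | [Li+].[Li+].[O-]C(=O)CCC1=C([O-])[C@@]2(C)CC[C@@H]1C(C)=C2 | intermediate
9 | 3-(2,4,6-trimethyl-3-oxobicyclo[2.2.2]oct-5-en-2-yl)propanoic acid, 2-methyl syn to the C5=C6 bridge | OC(=O)CC[C@@]1(C)C(=O)[C@@]2(C)CC[C@@H]1C(C)=C2 | intermediate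
10 | 2-(trimethylsilyl)ethyl 3-(2,4,6-trimethyl-3-oxobicyclo[2.2.2]oct-5-en-2-yl)propanoate | C[Si](C)(C)CCOC(=O)CC[C@@]1(C)C(=O)[C@@]2(C)CC[C@@H]1C(C)=C2 | intermediate
11 | 2-(trimethylsilyl)ethyl 3-(1',3',5'-trimethylspiro[oxirane-2,2'-bicyclo[2.2.2]oct[5]en]-3'-yl)propanoate, oxirane CH2 and 3'-methyl syn to the etheno bridge | C[Si](C)(C)CCOC(=O)CC[C@@]1(C)[C@]3(CO3)[C@@]2(C)CC[C@@H]1C(C)=C2 | intermediate
12 | 2-(trimethylsilyl)ethyl 3-(7-acetyl-4-formyl-4,8-dimethyl-1-oxaspiro[2.5]octan-8-yl)propanoate, formyl and acetyl cis | C[Si](C)(C)CCOC(=O)CC[C@@]1(C)[C@]2(CO2)[C@](C)(C=O)CC[C@@H]1C(C)=O | intermediate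
13 | 2-(trimethylsilyl)ethyl 3-(7-acetyl-4,8-dimethyl-1-oxaspiro[2.5]octan-8-yl)propanoate, 4-methyl trans to acetyl | C[Si](C)(C)CCOC(=O)CC[C@@]1(C)[C@]2(CO2)[C@@H](C)CC[C@@H]1C(C)=O | intermediate
14 | 2-(trimethylsilyl)ethyl 3-[7-(2-hydroxypropan-2-yl)-4,8-dimethyl-1-oxaspiro[2.5]octan-8-yl]propanoate | C[Si](C)(C)CCOC(=O)CC[C@@]1(C)[C@]2(CO2)[C@@H](C)CC[C@@H]1C(C)(C)O | intermediate
15 | 2-methylbut-1-en-3-yne | C=C(C)C#C | starting material
16 | 2-(trimethylsilyl)ethyl 3-[2-hydroxy-6-(2-hydroxypropan-2-yl)-1,3-dimethyl-2-(4-methylpent-4-en-2-yn-1-yl)cyclohexyl]propanoate | C[Si](C)(C)CCOC(=O)CC[C@@]1(C)[C@](O)(CC#CC(C)=C)[C@@H](C)CC[C@@H]1C(C)(C)O | intermediate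
17 | 2-(trimethylsilyl)ethyl 3-[7-(2-hydroxypropan-2-yl)-6,10-dimethyl-2-(prop-1-en-2-yl)-1-oxaspiro[4.5]dec-2-en-6-yl]propanoate | C[Si](C)(C)CCOC(=O)CC[C@@]1(C)[C@]2(CC=C(O2)C(C)=C)[C@@H](C)CC[C@@H]1C(C)(C)O | intermediate
18 | 2-(trimethylsilyl)ethyl 3-[6,10-dimethyl-2-(prop-1-en-2-yl)-7-{2-[(triethylsilyl)oxy]propan-2-yl}-1-oxaspiro[4.5]dec-2-en-6-yl]propanoate | C[Si](C)(C)CCOC(=O)CC[C@@]1(C)[C@]2(CC=C(O2)C(C)=C)[C@@H](C)CC[C@@H]1C(C)(C)O[Si](CC)(CC)CC | intermediate
19 | methyl 3-methylbut-2-enoate | COC(=O)C=C(C)C | starting material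
20 | methyl 2-diazo-3-methylbut-3-enoate | COC(=O)C(=[N+]=[N-])C(C)=C | intermediate
21 | divinylcyclopropane from 18 and 20: methyl 2-methyl-1-(prop-1-en-2-yl)-2-(spiro-dihydrofuranyl)cyclopropane-1-carboxylate (not isolated) | C[Si](C)(C)CCOC(=O)CC[C@@]1(C)[C@]2(CC=C(O2)C3(C)CC3(C(=O)OC)C(C)=C)[C@@H](C)CC[C@@H]1C(C)(C)O[Si](CC)(CC)CC | intermediate
22 | methyl 2',5,6',8-tetramethyl-2'-{3-oxo-3-[2-(trimethylsilyl)ethoxy]propyl}-3'-{2-[(triethylsilyl)oxy]propan-2-yl}-3,3a,4,7-tetrahydrospiro[cyclohepta[b]furan-2,1'-cyclohexane]-6-carboxylate | C[Si](C)(C)CCOC(=O)CC[C@@]1(C)[C@]2(CC3C(O2)=C(C)CC(C(=O)OC)=C(C)C3)[C@@H](C)CC[C@@H]1C(C)(C)O[Si](CC)(CC)CC | intermediate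
23 | the 3,4-dihydrospiro[cyclohepta[b]furan-2,1'-cyclohexane]-6-carboxylate (cycloheptatriene, sp3 C4) | C[Si](C)(C)CCOC(=O)CC[C@@]1(C)[C@]2(CC3=C(O2)C(C)=CC(C(=O)OC)=C(C)C3)[C@@H](C)CC[C@@H]1C(C)(C)O[Si](CC)(CC)CC | intermediate
24 | 3a,7-epidioxy adduct of 23 (endoperoxide, not isolated) | C[Si](C)(C)CCOC(=O)CC[C@@]1(C)[C@]2(CC34OOC(C(C)=C3O2)C(C(=O)OC)=C(C)C4)[C@@H](C)CC[C@@H]1C(C)(C)O[Si](CC)(CC)CC | intermediate
25 | 3a-hydroxy-7-oxo-3,3a,4,7-tetrahydro derivative (hydroxy dienone, not isolated) | C[Si](C)(C)CCOC(=O)CC[C@@]1(C)[C@]2(CC3(O)CC(C)=C(C(=O)OC)C(=O)C(C)=C3O2)[C@@H](C)CC[C@@H]1C(C)(C)O[Si](CC)(CC)CC | intermediate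
26 | methyl 2',5,6',8-tetramethyl-7-oxo-2'-{3-oxo-3-[2-(trimethylsilyl)ethoxy]propyl}-3'-{2-[(triethylsilyl)oxy]propan-2-yl}-3,7-dihydrospiro[cyclohepta[b]furan-2,1'-cyclohexane]-6-carboxylate | C[Si](C)(C)CCOC(=O)CC[C@@]1(C)[C@]2(CC3=CC(C)=C(C(=O)OC)C(=O)C(C)=C3O2)[C@@H](C)CC[C@@H]1C(C)(C)O[Si](CC)(CC)CC | intermediate
27 | 3-[3'-(2-hydroxypropan-2-yl)-6-(methoxycarbonyl)-2',5,6',8-tetramethyl-7-oxo-3,7-dihydrospiro[cyclohepta[b]furan-2,1'-cyclohexan]-2'-yl]propanoic acid (CNP0448476.1) | COC(=O)c1c(C)cc2c(c(C)c1=O)O[C@@]1(C2)[C@@H](C)CC[C@H](C(C)(C)O)[C@@]1(C)CCC(=O)O | target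

**Summary**

Total step count: 18.
Longest linear sequence: 17 steps (steps 1–13 and 15–18; step 14 is a one-step side branch).

Steps most likely to fail:

Step 4. The unactivated dienophile may add too slowly, so that thermal rearrangement or decomposition of the dienone competes at the temperature needed. Fallback: starting from 5, phenyl vinyl sulfone (toluene, 110 °C), an activated ethylene equivalent, should give the sulfonyl adduct F1 (isomers at the sulfonyl carbon are irrelevant). Li/NH3 followed by MeI then cleaves the C–S bond and the lactone C–O bond and methylates the enolate in one operation, which returns to the route at 9.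

Step 15. The carbenoid may be diverted to the enol ether double bond of the dihydrofuran (cyclopropanation or [3+2] there) or to C–H insertion, so that site selectivity is lost. Fallback: starting from 16, both tertiary alcohols are silylated with 1-(trimethylsilyl)imidazole to give the bis(trimethylsilyl) ether F2. Its only alkene, the isopropenyl group of the enyne, is cyclopropanated with 20 and Rh2(OPiv)4 to give the alkynyl vinylcyclopropane F3, and K2CO3/MeOH removes the silyl groups to give the diol F4. Ph3PAuNTf2 then closes the dihydrofuran to the divinylcyclopropane F5, which should undergo the Cope rearrangement on warming to the cycloheptadiene alcohol F6. Silylation with Et3SiOTf and 2,6-lutidine returns to the route at 22.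

Step 16. A second hydride abstraction from the triene (to an alkoxytropylium ion) or oxidative degradation of the enol ether may outrun the wanted dehydrogenation. Fallback: starting from 22, the doubly allylic C7 methylene is oxidised directly to the ketone (Rh2(cap)4, t-BuOOH, K2CO3, CH2Cl2) to give the cross-conjugated dienone F7. DDQ in dioxane then removes the C3a and C4 hydrogens, for which the tropone is the end point, and returns to the route at 26 without passing through 23–25.

Further compounds
F1 | step 4 | 4,6-dimethyl-7-(phenylsulfonyl)spiro[bicyclo[2.2.2]oct-5-ene-2,2'-oxolane]-3,5'-dione (drawn as one regioisomer, sulfonyl carbon undefined) | O=C1CC[C@]2(O1)C(=O)[C@@]3(C)C(S(=O)(=O)c4ccccc4)C[C@@H]2C(C)=C3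
F2 | step 15 | bis(trimethylsilyl) ether of 16 | C[Si](C)(C)CCOC(=O)CC[C@@]1(C)[C@](O[Si](C)(C)C)(CC#CC(C)=C)[C@@H](C)CC[C@@H]1C(C)(C)O[Si](C)(C)C
F3 | step 15 | alkynyl vinylcyclopropane from F2 and 20 (cyclopropane isomers) | C[Si](C)(C)CCOC(=O)CC[C@@]1(C)[C@](O[Si](C)(C)C)(CC#CC2(C)CC2(C(=O)OC)C(C)=C)[C@@H](C)CC[C@@H]1C(C)(C)O[Si](C)(C)C
F4 | step 15 | diol from desilylation of F3 | C[Si](C)(C)CCOC(=O)CC[C@@]1(C)[C@](O)(CC#CC2(C)CC2(C(=O)OC)C(C)=C)[C@@H](C)CC[C@@H]1C(C)(C)O
F5 | step 15 | dihydrofuranyl divinylcyclopropane with free tertiary alcohol (not isolated) | C[Si](C)(C)CCOC(=O)CC[C@@]1(C)[C@]2(CC=C(O2)C3(C)CC3(C(=O)OC)C(C)=C)[C@@H](C)CC[C@@H]1C(C)(C)O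
F6 | step 15 | cycloheptadiene 22 lacking the triethylsilyl group | C[Si](C)(C)CCOC(=O)CC[C@@]1(C)[C@]2(CC3C(O2)=C(C)CC(C(=O)OC)=C(C)C3)[C@@H](C)CC[C@@H]1C(C)(C)O
F7 | step 16 | 7-oxo-3,3a,4,7-tetrahydro dienone from 22 | C[Si](C)(C)CCOC(=O)CC[C@@]1(C)[C@]2(CC3C(O2)=C(C)C(=O)C(C(=O)OC)=C(C)C3)[C@@H](C)CC[C@@H]1C(C)(C)O[Si](CC)(CC)CC
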